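Ring numbering, kept for all intermediates: C1 (CH bearing isobutyryl), C2 (C=O), C3 (C(OH)-prenyl), C4 (C=O), C5 (CH-prenyl), C6 (CH2), C7 (CH-prenyl), C8 (C bearing CH3 and 4-methylpent-3-enyl).
Enabling feature: C3 lies between the C2 and C4 ketones and C5 is the α-carbon of C4. A C2–C5 bond therefore folds C2–C3–C4–C5 into a non-enolisable cyclobutane-1,3-dione, whose two carbonyl groups differ only through the stereogenic C6–C7–C8 tether.
Retrosynthetic cuts, in order: O3 protecting group; C1–C2 with C2–C5 re-joined (aldol/retro-aldol read backwards); the C3–O bond; the four-membered ring into a C5 ketene and a C3 ynol ether; C5–C6 (enolate alkylation); C7–C8 (Ireland–Claisen).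
Forward order: the chain is built first (C7–C8, then C5–C6, then the isopropyl ketone on C1). The cyclobutane ring follows by [2+2], and a transient six-membered ring (C1–C2) then opens at C2–C5 to the eight-membered ring.
Stereochemistry: C7 and C8 arise together in a reagent-controlled chair Ireland–Claisen of a geranyl ester. The trans O3/tether relation comes from face-selective hydroxylation, C3 from the choice between the diastereotopic carbonyls, and C1 and C5 from equilibration.

Key step: step 17

Assumption (step 2): the (R,R)-configured boron controller is written as the one that leads to (2R,3S)-7; its sense of induction is to be checked on 7, and the equally accessible (S,S)-reagent would replace it with no other change.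
Assumption (step 17): C1 and C5 are both epimerisable α-carbonyl positions and are taken to hold their thermodynamically preferred configuration in the natural product.

Step 1
Reactants: 1 geranyl acetate; 2 1-bromo-3-methylbut-2-ene (prenyl bromide)
Product: 4 geranyl 5-methylhex-4-enoate, via lithium enolate 3 (not isolated)
Conditions: LiN(i-Pr)2, THF, −78 °C; 2, DMPU, −78 → −30 °C
Reagents that add atoms: none
Why: This is the alkylation of an ester lithium enolate with a reactive allylic bromide; at this temperature the allyl ester enolate does not undergo the [3,3] shift, and no stereocentre is formed.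

Step 2
Reactants: 4 geranyl 5-methylhex-4-enoate
Product: 7 (2R,3S)-3-ethenyl-3,7-dimethyl-2-(3-methylbut-2-enyl)oct-6-enoic acid, via boron ketene acetal 5 (not isolated), via boron carboxylate 6 (not isolated)
Conditions: (R,R)-N,N'-(1,2-diphenylethane-1,2-diyl)bis[3,5-bis(trifluoromethyl)benzenesulfonamide], BBr3, CH2Cl2, 23 °C, evaporate; 4, i-Pr2NEt, CH2Cl2, −78 → 4 °C; H2O
Reagents that add atoms: none
Why: In this enantioselective boron-mediated Ireland–Claisen rearrangement, i-Pr2NEt in CH2Cl2 gives the Z(O) ketene acetal (prenyl cis to O–B) and the (E)-alkene puts the 4-methylpent-3-enyl chain pseudo-equatorial and the methyl group pseudo-axial in the chair, so C7 and C8 form together with prenyl and long chain syn along the C6–C7–C8–C1 zigzag, while the C2-symmetric sulfonamide ligand on boron selects the enolate face.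

Step 3
Reactants: 7 (2R,3S)-acid
Product: 8 (2R,3S)-3-ethenyl-3,7-dimethyl-2-(3-methylbut-2-enyl)oct-6-en-1-ol
Conditions: LiAlH4, Et2O, 0 → 23 °C
Reagents that add atoms: none
Why: Hydride reduction takes the carboxylic acid to the C6 primary alcohol and leaves the isolated alkenes and both stereocentres untouched.

Step 4
Reactants: 8 primary alcohol
Product: 9 (2R,3S)-3-ethenyl-1-iodo-3,7-dimethyl-2-(3-methylbut-2-enyl)oct-6-ene
Conditions: I2, PPh3, imidazole, CH2Cl2, 0 → 23 °C
Reagents that add atoms: iodine, II
Why: Appel-type iodination proceeds through the alkoxyphosphonium salt by SN2 at the primary C6 carbon under nearly neutral conditions that spare the three alkenes.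

Step 5
Reactants: 10 2-methylbut-3-en-2-ol; 11 trimethyl orthoacetate
Product: 13 methyl 5-methylhex-4-enoate, via mixed ketene acetal 12 (not isolated)
Conditions: EtCO2H (cat.), neat, 110 → 140 °C, MeOH distilled off
Reagents that add atoms: none
Why: The Johnson–Claisen rearrangement of a tertiary allylic alcohol delivers the trisubstituted (prenyl-type) alkene and the ester in one operation.

Step 6
Reactants: 13 methyl 5-methylhex-4-enoate; 9 iodide
Product: 15 methyl (4S,5S)-5-ethenyl-5,9-dimethyl-2,4-bis(3-methylbut-2-enyl)dec-8-enoate (both C5 epimers in ring numbering), via lithium enolate 14 (not isolated)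
Conditions: LiN(i-Pr)2, THF, −78 °C; 9, DMPU, −78 → 0 °C
Reagents that add atoms: none
Why: Ester enolate alkylation with a primary, β-branched iodide, helped by DMPU, forms C5–C6, and the lack of control at C5 does not matter because C5 becomes sp2 in ketene 26.

Step 7
Reactants: 15 vinyl ester
Product: 17 methyl (4S,5S)-5-(2-hydroxyethyl)-5,9-dimethyl-2,4-bis(3-methylbut-2-enyl)dec-8-enoate, via alkylborane 16 (not isolated)
Conditions: 9-BBN-H, THF, 0 → 40 °C; H2O2, aq NaOH, 0 °C
Reagents that add atoms: hydrogen peroxide, OO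
Why: In this chemoselective hydroboration–oxidation the bulky borane adds to the monosubstituted vinyl group far faster than to the three trisubstituted alkenes, places boron on the terminal carbon and does not reduce the ester.

Step 8
Reactants: 17 hydroxy ester
Product: 18 methyl (4S,5S)-5,9-dimethyl-2,4-bis(3-methylbut-2-enyl)-5-(2-oxoethyl)dec-8-enoate
Conditions: Dess–Martin periodinane, CH2Cl2, 0 → 23 °C
Reagents that add atoms: none
Why: Dess–Martin oxidation stops at the aldehyde and does not touch the alkenes.

Step 9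
Reactants: 18 aldehyde ester
Product: 19 methyl (4S,5S)-5-(2-hydroxy-3-methylbutyl)-5,9-dimethyl-2,4-bis(3-methylbut-2-enyl)dec-8-enoate (carbinol epimers)
Conditions: i-PrMgCl, LaCl3·2LiCl, THF, −78 °C
Reagents that add atoms: isopropylmagnesium chloride, CC(C)[Mg]Cl
Why: In this Grignard addition the aldehyde outcompetes the α-branched methyl ester at −78 °C, the lanthanum salt suppresses enolisation and β-hydride reduction, and the new carbinol centre is erased in step 10.

Step 10
Reactants: 19 carbinol ester
Product: 20 methyl (4S,5S)-5,9-dimethyl-5-(3-methyl-2-oxobutyl)-2,4-bis(3-methylbut-2-enyl)dec-8-enoate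
Conditions: Dess–Martin periodinane, CH2Cl2, 0 → 23 °C
Reagents that add atoms: none
Why: Dess–Martin oxidation of the secondary alcohol installs the isopropyl ketone whose CH2 group is C1.

Step 11
Reactants: 20 keto ester
Product: 21 (4S,5S)-5,9-dimethyl-5-(3-methyl-2-oxobutyl)-2,4-bis(3-methylbut-2-enyl)dec-8-enoic acid
Conditions: LiOH, THF/MeOH/H2O, 50 °C; 1 M HCl to pH 3
Reagents that add atoms: lithium hydroxide, [Li+].[OH-]
Why: In this saponification of a secondary-alkyl methyl ester, C7 and C8 are not α to any carbonyl group and cannot epimerise.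

Step 12
Reactants: 22 ethoxyacetylene; 2 prenyl bromide
Product: 24 1-ethoxy-5-methylhex-4-en-1-yne, via lithium ethoxyacetylide 23 (not isolated)
Conditions: n-BuLi, THF, −78 °C; 2, DMPU, −78 → 23 °C
Reagents that add atoms: none
Why: A lithium alkoxyacetylide is alkylated by SN2 at the primary carbon of the allylic bromide.

Step 13
Reactants: 21 keto acid; 24 ynol ether
Product: 27 3-ethoxy-2,4-diprenyl-4-(C6 tether)cyclobut-2-en-1-one (both C5 epimers), via acid chloride 25 (not isolated), via ketene 26 (not isolated)
Conditions: 1-chloro-N,N,2-trimethylprop-1-en-1-amine, CH2Cl2, 0 °C; 24 (3 equiv), Et3N, toluene, 45 °C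
Reagents that add atoms: none
Why: In this ketene–ynol ether [2+2] cycloaddition the nucleophilic prenyl-bearing alkyne carbon bonds to the ketene carbonyl carbon and C5 bonds to the ethoxy-bearing carbon, while the neutral chlorination and the excess of the electron-rich alkyne at moderate temperature are chosen so that intermolecular capture outruns reaction with the pendant alkenes.

Step 14
Reactants: 27 ethoxycyclobutenone
Product: 28 3-hydroxy-2,4-diprenyl-4-(C6 tether)cyclobut-2-en-1-one (enol of the 2,2,4-trisubstituted cyclobutane-1,3-dione)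
Conditions: 1 M HCl, THF, 23 °C
Reagents that add atoms: water, O
Why: Acid hydrolysis of the vinylogous ester gives a vinylogous acid whose fast tautomerism makes the two ring carbonyl carbons equivalent, so C5 is no longer stereogenic and both epimers of 27 converge on one compound.

Step 15
Reactants: 28 dione enol
Product: 30 trans-2-hydroxy-2,4-diprenyl-4-(C6 tether)cyclobutane-1,3-dione (O3 and the C5 tether on opposite ring faces), via potassium enolate 29 (not isolated)
Conditions: KN(SiMe3)2 (1.05 equiv), THF, −78 °C; 2-(phenylsulfonyl)-3-phenyloxaziridine, −78 → −20 °C; AcOH; chromatographic removal of the cis isomer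
Reagents that add atoms: 2-(phenylsulfonyl)-3-phenyloxaziridine, O=S(=O)(c1ccccc1)N1OC1c1ccccc1
Why: In this Davis α-hydroxylation of a β-dicarbonyl enolate only the far more acidic ring enol is deprotonated, the oxaziridine leaves the alkenes alone, and oxygen should arrive on the face of the flat ring that carries the slimmer C5 prenyl group, anti to the β-branched tether.

Step 16
Reactants: 30 trans hydroxy dione
Product: 31 trans-2-(methoxymethoxy)-2,4-diprenyl-4-(C6 tether)cyclobutane-1,3-dione
Conditions: MOMCl, i-Pr2NEt, CH2Cl2, 0 → 40 °C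
Reagents that add atoms: chloromethyl methyl ether, COCCl
Why: Methoxymethyl ether formation uses a non-nucleophilic amine base that cannot open the strained dione, and the resulting acetal ether cannot migrate to a neighbouring alkoxide.

Step 17
Reactants: 31 tetrasubstituted cyclobutane-1,3-dione
Product: 36 hyphenrone F methoxymethyl ether, via C1 enolate 32 (not isolated), via bicyclic alkoxide 33 (not isolated), via C5 enolate 34 (not isolated), via C1 diketonate 35 (not isolated)
Conditions: KN(SiMe3)2 (1.1 equiv), THF (0.01 M), −78 → 0 °C, then 23 °C; AcOH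
Reagents that add atoms: none
Why: Proposed new method: KN(SiMe3)2 removes a C1 proton of the isopropyl ketone (the isopropyl-side enolate could reach the ring only through an eight-membered transition state and returns by proton exchange), enolate 32 adds to a strained, non-enolisable ring carbonyl, and alkoxide 33 breaks the C2–C5 fusion bond in a retro-aldol step that releases the four-ring strain and gives enolate 34, which is drained by proton transfer from the much more acidic C1–H to β-diketonate 35. The closest known reaction types are the alkoxide-induced retro-Claisen opening of tetrasubstituted cyclobutane-1,3-diones and the de Mayo-type two-carbon expansion of 1-oxybicyclo[n.2.0]alkanones to cycloalkane-1,3-diones, but a carbon nucleophile tethered to such a dione has not been used in this way. The only ring closed directly is the six-membered ring C1–C2–C5–C6–C7–C8 of 33, by a 6-(enolexo)-exo-trig aldol, and the eight-membered ring is then revealed by fragmentation, not by cyclisation. C3 is fixed by the choice between the two diastereotopic carbonyl groups: in the chair with the C7 prenyl and C8 4-methylpent-3-enyl groups equatorial, attack on the pro-C2 carbonyl of trans-31 places only the small developing oxide opposite the axial C8 methyl group, whereas attack on the other carbonyl would force C3 into a syn-axial contact with that methyl group and turn the C5 prenyl group axial. C1 (between two carbonyls) and C5 (α to C4) are set by protonation under equilibrating conditions, with the slight excess of base and the liberated HN(SiMe3)2 shuttling protons before the acetic acid quench. The step needs cleavage of the fusion bond C2–C5 and not of the peripheral bond C2–C3, which is expected because a C3 carbanion would carry an oxygen lone pair that destabilises the planar enolate, because related bridgehead oxides open at the fusion bond, and because the acetal ether on O3 cannot move to the C2 oxide as a silyl or acyl group would.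

Step 18
Reactants: 36 hyphenrone F methoxymethyl ether
Product: 37 hyphenrone F
Conditions: ZnBr2, n-PrSH, CH2Cl2, 0 °C
Reagents that add atoms: none
Why: Lewis acid and thiol cleave the formaldehyde acetal within minutes and without a Brønsted acid, so the prenyl groups, the tertiary α-ketol and the settled C1 and C5 centres should survive.

Compound list (T = (2S,3S)-3,7-dimethyl-3-(3-methyl-2-oxobutyl)-2-(3-methylbut-2-enyl)oct-6-en-1-yl, attached through C6; prenyl = 3-methylbut-2-enyl)
1 | geranyl acetate, (2E)-3,7-dimethylocta-2,6-dienyl acetate | CC(C)=CCC/C(C)=C/COC(C)=O | starting material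
2 | 1-bromo-3-methylbut-2-ene (prenyl bromide) | CC(C)=CCBr | starting material
3 | lithium enolate of geranyl acetate | [Li+].[O-]C(=C)OC/C=C(\C)CCC=C(C)C | intermediate
4 | geranyl 5-methylhex-4-enoate | CC(C)=CCC/C(C)=C/COC(=O)CCC=C(C)C | intermediate
5 | Z(O)-boron ketene acetal of 4 (prenyl cis to O–B; boron held in the (R,R)-4,5-diphenyl-1,3-bis[3,5-bis(trifluoromethyl)phenylsulfonyl]-1,3,2-diazaborolidine ring) | CC(C)=CC/C=C(\OB1N(S(=O)(=O)c2cc(C(F)(F)F)cc(C(F)(F)F)c2)[C@H](c2ccccc2)[C@@H](c2ccccc2)N1S(=O)(=O)c1cc(C(F)(F)F)cc(C(F)(F)F)c1)OC/C=C(\C)CCC=C(C)C | intermediate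
6 | diazaborolidinyl carboxylate of acid 7 | CC(C)=CCC[C@](C=C)(C)[C@@H](CC=C(C)C)C(=O)OB1N(S(=O)(=O)c2cc(C(F)(F)F)cc(C(F)(F)F)c2)[C@H](c2ccccc2)[C@@H](c2ccccc2)N1S(=O)(=O)c1cc(C(F)(F)F)cc(C(F)(F)F)c1 | intermediate
7 | (2R,3S)-3-ethenyl-3,7-dimethyl-2-(3-methylbut-2-enyl)oct-6-enoic acid | CC(C)=CCC[C@](C=C)(C)[C@@H](CC=C(C)C)C(=O)O | intermediate
8 | (2R,3S)-3-ethenyl-3,7-dimethyl-2-(3-methylbut-2-enyl)oct-6-en-1-ol | CC(C)=CCC[C@](C=C)(C)[C@@H](CC=C(C)C)CO | intermediate
9 | (2R,3S)-3-ethenyl-1-iodo-3,7-dimethyl-2-(3-methylbut-2-enyl)oct-6-ene | CC(C)=CCC[C@](C=C)(C)[C@@H](CC=C(C)C)CI | intermediate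
10 | 2-methylbut-3-en-2-ol | CC(C)(O)C=C | starting material
11 | trimethyl orthoacetate | CC(OC)(OC)OC | starting material
12 | 1-methoxyethenyl 2-methylbut-3-en-2-yl ether (mixed ketene acetal) | C=C(OC)OC(C)(C)C=C | intermediate
13 | methyl 5-methylhex-4-enoate | COC(=O)CCC=C(C)C | intermediate
14 | lithium enolate of 13 (geometry of no consequence) | [Li+].[O-]C(OC)=CCC=C(C)C | intermediate
15 | methyl (4S,5S)-5-ethenyl-5,9-dimethyl-2,4-bis(3-methylbut-2-enyl)dec-8-enoate, C2 epimers | CC(C)=CCC[C@](C=C)(C)[C@@H](CC=C(C)C)CC(CC=C(C)C)C(=O)OC | intermediate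
16 | B-alkyl-9-borabicyclo[3.3.1]nonane from 15, boron on the terminal carbon of the former vinyl group | CC(C)=CCC[C@](CCB1C2CCCC1CCC2)(C)[C@@H](CC=C(C)C)CC(CC=C(C)C)C(=O)OC | intermediate
17 | methyl (4S,5S)-5-(2-hydroxyethyl)-5,9-dimethyl-2,4-bis(3-methylbut-2-enyl)dec-8-enoate | CC(C)=CCC[C@](CCO)(C)[C@@H](CC=C(C)C)CC(CC=C(C)C)C(=O)OC | intermediate
18 | methyl (4S,5S)-5,9-dimethyl-2,4-bis(3-methylbut-2-enyl)-5-(2-oxoethyl)dec-8-enoate | CC(C)=CCC[C@](CC=O)(C)[C@@H](CC=C(C)C)CC(CC=C(C)C)C(=O)OC | intermediate
19 | methyl (4S,5S)-5-(2-hydroxy-3-methylbutyl)-5,9-dimethyl-2,4-bis(3-methylbut-2-enyl)dec-8-enoate, carbinol epimers | CC(C)=CCC[C@](CC(O)C(C)C)(C)[C@@H](CC=C(C)C)CC(CC=C(C)C)C(=O)OC | intermediate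
20 | methyl (4S,5S)-5,9-dimethyl-5-(3-methyl-2-oxobutyl)-2,4-bis(3-methylbut-2-enyl)dec-8-enoate | CC(C)=CCC[C@](CC(=O)C(C)C)(C)[C@@H](CC=C(C)C)CC(CC=C(C)C)C(=O)OC | intermediate
21 | (4S,5S)-5,9-dimethyl-5-(3-methyl-2-oxobutyl)-2,4-bis(3-methylbut-2-enyl)dec-8-enoic acid, C2 epimers | CC(C)=CCC[C@](CC(=O)C(C)C)(C)[C@@H](CC=C(C)C)CC(CC=C(C)C)C(=O)O | intermediate
22 | ethoxyacetylene | CCOC#C | starting material
23 | lithium ethoxyacetylide | [Li+].[C-]#COCC | intermediate
24 | 1-ethoxy-5-methylhex-4-en-1-yne | CCOC#CCC=C(C)C | intermediate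
25 | acid chloride of 21 | CC(C)=CCC[C@](CC(=O)C(C)C)(C)[C@@H](CC=C(C)C)CC(CC=C(C)C)C(=O)Cl | intermediate
26 | ketene T(prenyl)C=C=O, ketene α-carbon = C5 | CC(C)=CCC[C@](CC(=O)C(C)C)(C)[C@@H](CC=C(C)C)CC(CC=C(C)C)=C=O | intermediate
27 | 3-ethoxy-2,4-bis(3-methylbut-2-enyl)-4-T-cyclobut-2-en-1-one, both epimers at the ring sp3 carbon (C5) | CC(C)=CCC[C@](CC(=O)C(C)C)(C)[C@@H](CC=C(C)C)CC1(CC=C(C)C)C(=O)C(CC=C(C)C)=C1OCC | intermediate
28 | 3-hydroxy-2,4-bis(3-methylbut-2-enyl)-4-T-cyclobut-2-en-1-one (enol of the cyclobutane-1,3-dione, tautomers interconvert) | CC(C)=CCC[C@](CC(=O)C(C)C)(C)[C@@H](CC=C(C)C)CC1(CC=C(C)C)C(=O)C(CC=C(C)C)=C1O | intermediate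
29 | potassium enolate of 28 | CC(C)=CCC[C@](CC(=O)C(C)C)(C)[C@@H](CC=C(C)C)CC1(CC=C(C)C)C(=O)C(CC=C(C)C)=C1[O-].[K+] | intermediate
30 | trans-2-hydroxy-2,4-bis(3-methylbut-2-enyl)-4-T-cyclobutane-1,3-dione (OH and T on opposite faces, OH cis to the C5 prenyl) | CC(C)=CCC[C@](CC(=O)C(C)C)(C)[C@@H](CC=C(C)C)C[C@]1(CC=C(C)C)C(=O)[C@](O)(CC=C(C)C)C1=O | intermediate
31 | trans-2-(methoxymethoxy)-2,4-bis(3-methylbut-2-enyl)-4-T-cyclobutane-1,3-dione | CC(C)=CCC[C@](CC(=O)C(C)C)(C)[C@@H](CC=C(C)C)C[C@]1(CC=C(C)C)C(=O)[C@](OCOC)(CC=C(C)C)C1=O | intermediate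
32 | potassium C1 enolate of 31 (enolate geometry of no consequence) | CC(C)=CCC[C@](C=C([O-])C(C)C)(C)[C@@H](CC=C(C)C)C[C@]1(CC=C(C)C)C(=O)[C@](OCOC)(CC=C(C)C)C1=O.[K+] | intermediate
33 | potassium cis-fused bicyclo[4.2.0]octan-1-olate (oxide on C2, C4 ketone in the four-membered ring, isobutyryl equatorial on C1) | CC(C)=CCC[C@]1(C)[C@@H](CC=C(C)C)C[C@]2(CC=C(C)C)C(=O)[C@](OCOC)(CC=C(C)C)[C@]2([O-])[C@H]1C(=O)C(C)C.[K+] | intermediate
34 | potassium C4/C5 enolate of the eight-membered triketone (ring-cis C5=C4) | CC(C)=CCC[C@]1(C)[C@@H](CC=C(C)C)C/C(CC=C(C)C)=C(/[O-])[C@](OCOC)(CC=C(C)C)C(=O)[C@H]1C(=O)C(C)C.[K+] | intermediate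
35 | potassium C1 β-diketonate of 36 | CC(C)=CCC[C@]1(C)[C@@H](CC=C(C)C)C[C@H](CC=C(C)C)C(=O)[C@](OCOC)(CC=C(C)C)C(=O)C1=C([O-])C(C)C.[K+] | intermediate
36 | hyphenrone F methoxymethyl ether, (1R,3R,5S,7S,8R) in the ring numbering used here | CC(C)=CCC[C@]1(C)[C@@H](CC=C(C)C)C[C@H](CC=C(C)C)C(=O)[C@](OCOC)(CC=C(C)C)C(=O)[C@H]1C(=O)C(C)C | intermediate
37 | hyphenrone F, (1R,3R,5S,7S,8R) in the ring numbering used here | CC(C)=CCC[C@]1(C)[C@@H](CC=C(C)C)C[C@H](CC=C(C)C)C(=O)[C@](O)(CC=C(C)C)C(=O)[C@H]1C(=O)C(C)C | target

Total steps: 18. Longest linear sequence: 16 (steps 1–4, 6–11, 13–18).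

Steps most likely to fail

Step 17. After the aldol closure the alkoxide may break the peripheral C2–C3 bond and not the fusion bond. The enolate may also add to the other carbonyl group, or proton exchange with the isopropyl-side enolate may stall the reaction.
The fallback uses known chemistry, sets out from 21 (as its acid chloride 25) and comes back at 36.
- Methyl glycolate is protected with MOMCl and i-Pr2NEt to methyl 2-(methoxymethoxy)acetate F1.
- The lithium enolate of F1 is prenylated with 2 to racemic methyl 2-(methoxymethoxy)-5-methylhex-4-enoate F2.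
- The lithium enolate of F2 is C-acylated with 25 at −78 °C to the acyclic β-keto ester F3, which carries C2 as methyl ester, the quaternary C3 and the C4 ketone.
- F3 is closed at C1–C2 by a Dieckmann-type Claisen condensation of the C1 ketone enolate on the C2 ester under high dilution (KN(SiMe3)2, THF), with the β-diketonate as thermodynamic sink.
- C3 is not controlled on this path, so its epimers would be separated at the stage of 36.

Step 13. Dehydrochlorination of the α-branched acid chloride and capture by the hindered internal ynol ether may both be slow. That would leave time for intramolecular [2+2] capture of the ketene by the C7 prenyl alkene, or for dimerisation.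
The fallback moves the C3–prenyl bond formation to after the ring construction. It sets out from 21 (via 25 and 26) and 22 and comes back at 28.
- The ketene is trapped with the unhindered parent alkyne 22 to give 3-ethoxy-4-(3-methylbut-2-enyl)-4-T-cyclobut-2-en-1-one F4.
- Aqueous HCl in THF gives 3-hydroxy-4-(3-methylbut-2-enyl)-4-T-cyclobut-2-en-1-one F5.
- A Tsuji–Trost C-allylation of this vinylogous acid with one equivalent of prenyl acetate (Pd(PPh3)4, Et3N, THF) attaches the linear prenyl group at C3.

Step 15. Oxygen transfer to a very stabilised enolate may be sluggish, the two ring faces may be poorly distinguished, and the tertiary alkoxide may undergo base-induced acyloin-type rearrangement.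
The fallback replaces oxygen-atom transfer by C–O coupling with a bulky partner. It sets out from 29 and comes back at 30.
- The enolate is treated at −78 °C with 2,2,6,6-tetramethyl-1-oxopiperidinium tetrafluoroborate to give the trans C3 alkoxyamine F6.
- The large piperidinyloxy group should sharpen the preference for the face opposite the tether, and no free alkoxide appears.
- After separation of isomers the N–O bond is cleaved with zinc dust in AcOH/THF/H2O.

Further compounds
F1 | step 17 | methyl 2-(methoxymethoxy)acetate | COCOCC(=O)OC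
F2 | step 17 | methyl 2-(methoxymethoxy)-5-methylhex-4-enoate (racemic) | COCOC(CC=C(C)C)C(=O)OC
F3 | step 17 | methyl 2-(methoxymethoxy)-2,4-bis(3-methylbut-2-enyl)-3-oxo-5-[(C7,C8)-chain]pentanoate, i.e. MeO2C(C2)–C3(OMOM)(prenyl)–C4(=O)–C5H(prenyl)–T, C3 and C5 epimers | CC(C)=CCC[C@](CC(=O)C(C)C)(C)[C@@H](CC=C(C)C)CC(CC=C(C)C)C(=O)C(OCOC)(CC=C(C)C)C(=O)OC
F4 | step 13 | 3-ethoxy-4-(3-methylbut-2-enyl)-4-T-cyclobut-2-en-1-one | CC(C)=CCC[C@](CC(=O)C(C)C)(C)[C@@H](CC=C(C)C)CC1(CC=C(C)C)C(=O)C=C1OCC
F5 | step 13 | 3-hydroxy-4-(3-methylbut-2-enyl)-4-T-cyclobut-2-en-1-one | CC(C)=CCC[C@](CC(=O)C(C)C)(C)[C@@H](CC=C(C)C)CC1(CC=C(C)C)C(=O)C=C1O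
F6 | step 15 | trans-2,4-bis(3-methylbut-2-enyl)-2-(2,2,6,6-tetramethylpiperidin-1-yloxy)-4-T-cyclobutane-1,3-dione | CC(C)=CCC[C@](CC(=O)C(C)C)(C)[C@@H](CC=C(C)C)C[C@]1(CC=C(C)C)C(=O)[C@](ON2C(C)(C)CCCC2(C)C)(CC=C(C)C)C1=O
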